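The 14-membered carbocycle is closed in the last step by forming the bond between the tertiary carbinol carbon C3 and the alkene carbon C4 (ring numbered from the acetoxy carbon C1). An intramolecular Nozaki–Hiyama–Kishi reaction unites two electrophilic carbons, a C3 methyl ketone and a C4 (E)-alkenyl iodide, and delivers macrocycle, E-alkene and C3 stereocentre in one operation. It exploits the tertiary allylic alcohol next to the trans C4=C5 bond: the E geometry keeps the alkenylchromium off the C9 ketone, and the C1 acetate steers the new centre. The precursor is an open-chain iodo diketone that already carries the butenolide ring, assembled by indium Barbier coupling and ring-closing metathesis.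

Key step: step 17

Numbering used below: ring carbons are C1 (acetoxy carbon), C2, C3 (carbinol), C4=C5, C6, C7 (methyl-bearing), C8, C9 (ketone), C10, C11=C12 (butenolide alkene), C13 (butenolide oxygen-bearing carbon) and C15 (isopropyl-bearing); C14 is the lactone carbonyl.

Assumption: methyl hydrogen (R)-3-methylglutarate, (S)-4-benzyl-1,3-oxazolidin-2-one, D-proline and 2-(bromomethyl)acrylic acid are purchased.

Step 1
Reactants: 1 methyl hydrogen (R)-3-methylglutarate
Product: 3 (4R)-4-methyloxan-2-one, via hydroxy ester 2 (not isolated)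
Conditions: BH3·SMe2, THF, 0 °C to rt; MeOH quench; then TsOH (cat.), toluene, rt
Reagents that add atoms: none
Why: Borane reduces the free carboxylic acid chemoselectively beside the methyl ester, and the δ-hydroxy ester 2 then lactonises by acid-catalysed transesterification without touching the future C7 stereocentre.

Step 2
Reactants: 3 (4R)-4-methyloxan-2-one
Product: 4 (4R)-4-methyloxan-2-ol (anomer mixture)
Conditions: iBu2AlH, CH2Cl2, −78 °C; aq. KNaC4H4O6 work-up
Reagents that add atoms: none
Why: Low-temperature hydride delivery stops at the lactol oxidation level, the standard partial reduction of a δ-lactone.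

Step 3
Reactants: 4 (4R)-4-methyloxan-2-ol
Product: 5 (3S,5E)-6-iodo-3-methylhex-5-en-1-ol
Conditions: CrCl2, CHI3, THF/1,4-dioxane, 0 °C to rt
Reagents that add atoms: iodoform, IC(I)I
Why: Takai olefination on the open hydroxy-aldehyde tautomer of the lactol, in which the geminal dichromium reagent made from CHI3 and CrCl2 adds to the aldehyde and eliminates to the E-alkenyl iodide (C4=C5) while the free alcohol is tolerated.

Step 4
Reactants: 5 (3S,5E)-6-iodo-3-methylhex-5-en-1-ol
Product: 6 (3S,5E)-6-iodo-3-methylhex-5-enal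
Conditions: Dess–Martin periodinane, CH2Cl2, 0 °C to rt
Reagents that add atoms: none
Why: Dess–Martin oxidation of the primary alcohol under near-neutral conditions that spare the alkenyl iodide and cannot epimerise the β-stereocentre.

Step 5
Reactants: 7 (S)-4-benzyl-1,3-oxazolidin-2-one; 8 3-methylbutanoyl chloride
Product: 9 (4S)-4-benzyl-3-(3-methylbutanoyl)-1,3-oxazolidin-2-one
Conditions: Et3N, DMAP (cat.), CH2Cl2, 0 °C to rt
Reagents that add atoms: none
Why: N-acylation of the oxazolidinone by nucleophilic acyl substitution under DMAP catalysis.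

Step 6
Reactants: 9 (4S)-4-benzyl-3-(3-methylbutanoyl)-1,3-oxazolidin-2-one; 10 acrolein
Product: 12 (4S)-4-benzyl-3-[(2S,3R)-3-hydroxy-2-(propan-2-yl)pent-4-enoyl]-1,3-oxazolidin-2-one, via dibutylboron Z-enolate 11 (not isolated)
Conditions: Bu2BOTf, iPr2NEt, CH2Cl2, 0 °C; acrolein, −78 to 0 °C; then pH 7 buffer, MeOH, H2O2
Reagents that add atoms: none
Why: Evans syn-aldol reaction in which the Z-enolate 11 adds 1,2 to acrolein through a Zimmerman–Traxler chair whose enolate face is fixed by the benzyl group of the auxiliary, setting C15 and C13 (2S,3R, syn).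

Step 7
Reactants: 12 (4S)-4-benzyl-3-[(2S,3R)-3-hydroxy-2-(propan-2-yl)pent-4-enoyl]-1,3-oxazolidin-2-one
Product: 13 (4S)-4-benzyl-3-[(2S,3R)-3-{[tert-butyl(dimethyl)silyl]oxy}-2-(propan-2-yl)pent-4-enoyl]-1,3-oxazolidin-2-one
Conditions: TBSOTf, 2,6-lutidine, CH2Cl2, −78 to 0 °C
Reagents that add atoms: tert-butyldimethylsilyl triflate (TBSOTf), CC(C)(C)[Si](C)(C)OS(=O)(=O)C(F)(F)F
Why: Silylation of the secondary allylic alcohol with a silyl triflate and a hindered base, which protects the C13 oxygen without retro-aldol cleavage.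

Step 8
Reactants: 13 (4S)-4-benzyl-3-[(2S,3R)-3-{[tert-butyl(dimethyl)silyl]oxy}-2-(propan-2-yl)pent-4-enoyl]-1,3-oxazolidin-2-one
Product: 14 (2R,3R)-3-{[tert-butyl(dimethyl)silyl]oxy}-2-(propan-2-yl)pent-4-en-1-ol
Conditions: LiBH4, MeOH (2 equiv), THF, 0 °C
Reagents that add atoms: none
Why: Reductive removal of the auxiliary, in which the borohydride reduces the exocyclic imide carbonyl to the primary alcohol and releases the oxazolidinone while silyl ether and alkene stay inert.

Step 9
Reactants: 14 (2R,3R)-3-{[tert-butyl(dimethyl)silyl]oxy}-2-(propan-2-yl)pent-4-en-1-ol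
Product: 15 (2S,3R)-3-{[tert-butyl(dimethyl)silyl]oxy}-2-(propan-2-yl)pent-4-enal
Conditions: Dess–Martin periodinane, CH2Cl2, 0 °C to rt
Reagents that add atoms: none
Why: Dess–Martin oxidation gives the α-branched aldehyde (C1) under conditions too mild to epimerise C15 or eliminate the β-silyloxy group.

Step 10
Reactants: 15 (2S,3R)-3-{[tert-butyl(dimethyl)silyl]oxy}-2-(propan-2-yl)pent-4-enal; 16 acetone
Product: 17 (4S,5R,6R)-6-{[tert-butyl(dimethyl)silyl]oxy}-4-hydroxy-5-(propan-2-yl)oct-7-en-2-one
Conditions: D-proline (30 mol%), acetone/DMSO 1:4, rt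
Reagents that add atoms: none
Why: Proline-catalysed direct aldol reaction (enamine catalysis) in which the acetone enamine of D-proline attacks the Si face of the aldehyde in the hydrogen-bonded transition state, the mirror image of the L-proline case that gives (R)-ketols from α-branched aldehydes, so the C1 carbinol (4S) is set under catalyst control.

Step 11
Reactants: 17 (4S,5R,6R)-6-{[tert-butyl(dimethyl)silyl]oxy}-4-hydroxy-5-(propan-2-yl)oct-7-en-2-one
Product: 18 (3R,4R,5S)-3-{[tert-butyl(dimethyl)silyl]oxy}-7-oxo-4-(propan-2-yl)oct-1-en-5-yl acetate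
Conditions: Ac2O, pyridine, DMAP (cat.), CH2Cl2, 0 °C
Reagents that add atoms: acetic anhydride, CC(=O)OC(C)=O
Why: Acylation of the only free hydroxyl under weakly basic conditions at low temperature, which should not trigger β-elimination of the β-acetoxy ketone.

Step 12
Reactants: 18 (3R,4R,5S)-3-{[tert-butyl(dimethyl)silyl]oxy}-7-oxo-4-(propan-2-yl)oct-1-en-5-yl acetate
Product: 19 (3R,4S,5S)-3-hydroxy-7-oxo-4-(propan-2-yl)oct-1-en-5-yl acetate
Conditions: HF·pyridine, pyridine, THF, 0 °C to rt
Reagents that add atoms: none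
Why: Fluoride cleavage of the allylic silyl ether under buffered, mildly acidic conditions that leave the acetate and the ketone intact and disfavour acetyl migration.

Step 13
Reactants: 19 (3R,4S,5S)-3-hydroxy-7-oxo-4-(propan-2-yl)oct-1-en-5-yl acetate; 20 2-(bromomethyl)acrylic acid
Product: 21 (3R,4R,5S)-5-(acetyloxy)-7-oxo-4-(propan-2-yl)oct-1-en-3-yl 2-(bromomethyl)prop-2-enoate
Conditions: N,N'-diisopropylcarbodiimide, DMAP (cat.), CH2Cl2, 0 °C
Reagents that add atoms: none
Why: Steglich esterification of the secondary allylic alcohol, which reacts from its open-chain form because the tertiary hydroxyl of the hemiketal tautomer is not acylated.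

Step 14
Reactants: 21 (3R,4R,5S)-5-(acetyloxy)-7-oxo-4-(propan-2-yl)oct-1-en-3-yl 2-(bromomethyl)prop-2-enoate; 6 (3S,5E)-6-iodo-3-methylhex-5-enal
Product: 22 (3R,4R,5S)-5-(acetyloxy)-7-oxo-4-(propan-2-yl)oct-1-en-3-yl (6S,8E)-4-hydroxy-9-iodo-6-methyl-2-methylidenenon-8-enoate (epimer mixture at the new carbinol C9)
Conditions: In powder, THF/H2O 3:1, rt
Reagents that add atoms: none
Why: Indium-mediated Barbier allylation in aqueous THF, in which the 2-(alkoxycarbonyl)allyl unit adds with allylic transposition to the aldehyde far faster than to the methyl ketone and tolerates acetate, ester and alkenyl iodide; the new carbinol centre is formed unselectively and is erased in the next step.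

Step 15
Reactants: 22 (3R,4R,5S)-5-(acetyloxy)-7-oxo-4-(propan-2-yl)oct-1-en-3-yl (6S,8E)-4-hydroxy-9-iodo-6-methyl-2-methylidenenon-8-enoate
Product: 23 (3R,4R,5S)-5-(acetyloxy)-7-oxo-4-(propan-2-yl)oct-1-en-3-yl (6S,8E)-9-iodo-6-methyl-2-methylidene-4-oxonon-8-enoate
Conditions: Dess–Martin periodinane, CH2Cl2, 0 °C
Reagents that add atoms: none
Why: Dess–Martin oxidation of the only free alcohol to the C9 ketone under non-basic conditions, which avoids both translactonisation of the γ-hydroxy ester and migration of the methylidene double bond.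

Step 16
Reactants: 23 (3R,4R,5S)-5-(acetyloxy)-7-oxo-4-(propan-2-yl)oct-1-en-3-yl (6S,8E)-9-iodo-6-methyl-2-methylidene-4-oxonon-8-enoate
Product: 24 (5R)-5-[(3R,4S)-4-(acetyloxy)-2-methyl-6-oxoheptan-3-yl]-3-[(4S,6E)-7-iodo-4-methyl-2-oxohept-6-en-1-yl]furan-2(5H)-one
Conditions: second-generation Grubbs catalyst, (H2IMes)(PCy3)Cl2Ru=CHPh (10 mol%), 1,4-benzoquinone (20 mol%), toluene, 0.005 M, 80 °C
Reagents that add atoms: none
Why: Ring-closing metathesis of the allylic-ester vinyl group onto the 1,1-disubstituted acrylate closes the five-membered butenolide (C11=C12) with loss of ethene, the usual route to α-substituted butenolides, while the E-alkenyl iodide is a poor partner for the ruthenium carbene and benzoquinone suppresses double-bond migration.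

Step 17
Reactants: 24 (5R)-5-[(3R,4S)-4-(acetyloxy)-2-methyl-6-oxoheptan-3-yl]-3-[(4S,6E)-7-iodo-4-methyl-2-oxohept-6-en-1-yl]furan-2(5H)-one
Product: 26 CNP0200490.2 (the target macrocycle), via alkenylchromium dichloride 25 (not isolated)
Conditions: CrCl2 (12 equiv), NiCl2 (0.1 equiv), degassed DMSO/THF 3:1, 0.002 M, slow addition of 24, rt to 40 °C; then H2O, ethylenediamine
Reagents that add atoms: none
Why: Nozaki–Hiyama–Kishi reaction: zerovalent nickel formed from NiCl2 and CrCl2 inserts into the carbon–iodine bond of 24, transmetalation gives the (E)-alkenylchromium dichloride 25 with retention of geometry, and its carbon C4 adds to the chromium-bound C3 ketone, so a halide carbon and a carbonyl carbon, both electrophilic, are joined reductively and the alkoxide is freed on work-up. The closest known reaction type is the NHK macrocyclisation of alkenyl iodides onto carbonyl groups used for cembranoid-size rings, here with a ketone as acceptor. The 14-membered carbocycle closes in a 14-exo-trig mode, the carbonyl oxygen staying outside the ring. The new C3 stereocentre is controlled by the C1 acetoxy stereocentre: addition anti to the β-oxygen (1,3-anti induction, with the C–OAc and C=O dipoles opposed on the chromium-bound carbonyl), in a transition state stiffened by the butenolide ring and the E-alkene, should give the (3S)-alcohol. The step needs chemoselectivity for the C3 ketone over the C9 ketone, the lactone and the acetate: the E geometry of 25 secures the first because addition to C9 would form a trans-cyclohexene, organochromium reagents do not attack esters, and high dilution with slow addition suppresses intermolecular coupling.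

Compound list
1 | methyl hydrogen (R)-3-methylglutarate | COC(=O)C[C@H](C)CC(=O)O | starting material
2 | methyl (3R)-5-hydroxy-3-methylpentanoate | COC(=O)C[C@H](C)CCO | intermediate (not isolated)
3 | (4R)-4-methyloxan-2-one | O=C1C[C@H](C)CCO1 | intermediate
4 | (4R)-4-methyloxan-2-ol (anomer mixture) | OC1C[C@H](C)CCO1 | intermediate
5 | (3S,5E)-6-iodo-3-methylhex-5-en-1-ol | I/C=C/C[C@H](C)CCO | intermediate
6 | (3S,5E)-6-iodo-3-methylhex-5-enal | I/C=C/C[C@H](C)CC=O | intermediate
7 | (S)-4-benzyl-1,3-oxazolidin-2-one | O=C1N[C@@H](Cc2ccccc2)CO1 | starting material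
8 | 3-methylbutanoyl chloride | CC(C)CC(=O)Cl | starting material
9 | (4S)-4-benzyl-3-(3-methylbutanoyl)-1,3-oxazolidin-2-one | CC(C)CC(=O)N1[C@@H](Cc2ccccc2)COC1=O | intermediate
10 | acrolein | C=CC=O | starting material
11 | dibutylboron (Z)-enolate of 9 | CCCCB(CCCC)O/C(=C\C(C)C)N1[C@@H](Cc2ccccc2)COC1=O | intermediate (not isolated)
12 | (4S)-4-benzyl-3-[(2S,3R)-3-hydroxy-2-(propan-2-yl)pent-4-enoyl]-1,3-oxazolidin-2-one | C=C[C@@H](O)[C@H](C(C)C)C(=O)N1[C@@H](Cc2ccccc2)COC1=O | intermediate
13 | (4S)-4-benzyl-3-[(2S,3R)-3-{[tert-butyl(dimethyl)silyl]oxy}-2-(propan-2-yl)pent-4-enoyl]-1,3-oxazolidin-2-one | C=C[C@@H](O[Si](C)(C)C(C)(C)C)[C@H](C(C)C)C(=O)N1[C@@H](Cc2ccccc2)COC1=O | intermediate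
14 | (2R,3R)-3-{[tert-butyl(dimethyl)silyl]oxy}-2-(propan-2-yl)pent-4-en-1-ol | C=C[C@@H](O[Si](C)(C)C(C)(C)C)[C@H](C(C)C)CO | intermediate
15 | (2S,3R)-3-{[tert-butyl(dimethyl)silyl]oxy}-2-(propan-2-yl)pent-4-enal | C=C[C@@H](O[Si](C)(C)C(C)(C)C)[C@H](C(C)C)C=O | intermediate
16 | acetone | CC(C)=O | starting material
17 | (4S,5R,6R)-6-{[tert-butyl(dimethyl)silyl]oxy}-4-hydroxy-5-(propan-2-yl)oct-7-en-2-one | C=C[C@@H](O[Si](C)(C)C(C)(C)C)[C@H](C(C)C)[C@@H](O)CC(C)=O | intermediate
18 | (3R,4R,5S)-3-{[tert-butyl(dimethyl)silyl]oxy}-7-oxo-4-(propan-2-yl)oct-1-en-5-yl acetate | C=C[C@@H](O[Si](C)(C)C(C)(C)C)[C@H](C(C)C)[C@@H](OC(C)=O)CC(C)=O | intermediate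
19 | (3R,4S,5S)-3-hydroxy-7-oxo-4-(propan-2-yl)oct-1-en-5-yl acetate | C=C[C@@H](O)[C@H](C(C)C)[C@@H](OC(C)=O)CC(C)=O | intermediate
20 | 2-(bromomethyl)acrylic acid | C=C(CBr)C(=O)O | starting material
21 | (3R,4R,5S)-5-(acetyloxy)-7-oxo-4-(propan-2-yl)oct-1-en-3-yl 2-(bromomethyl)prop-2-enoate | C=C[C@@H](OC(=O)C(=C)CBr)[C@H](C(C)C)[C@@H](OC(C)=O)CC(C)=O | intermediate
22 | (3R,4R,5S)-5-(acetyloxy)-7-oxo-4-(propan-2-yl)oct-1-en-3-yl (6S,8E)-4-hydroxy-9-iodo-6-methyl-2-methylidenenon-8-enoate (C9 epimers) | C=C[C@@H](OC(=O)C(=C)CC(O)C[C@@H](C)C/C=C/I)[C@H](C(C)C)[C@@H](OC(C)=O)CC(C)=O | intermediate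
23 | (3R,4R,5S)-5-(acetyloxy)-7-oxo-4-(propan-2-yl)oct-1-en-3-yl (6S,8E)-9-iodo-6-methyl-2-methylidene-4-oxonon-8-enoate | C=C[C@@H](OC(=O)C(=C)CC(=O)C[C@@H](C)C/C=C/I)[C@H](C(C)C)[C@@H](OC(C)=O)CC(C)=O | intermediate
24 | (5R)-5-[(3R,4S)-4-(acetyloxy)-2-methyl-6-oxoheptan-3-yl]-3-[(4S,6E)-7-iodo-4-methyl-2-oxohept-6-en-1-yl]furan-2(5H)-one | I/C=C/C[C@H](C)CC(=O)CC1=C[C@@H](OC1=O)[C@H](C(C)C)[C@@H](OC(C)=O)CC(C)=O | intermediate
25 | (E)-alkenylchromium dichloride derived from 24 (CrCl2 in place of iodine, solvent ligands omitted) | Cl[Cr](Cl)/C=C/C[C@H](C)CC(=O)CC1=C[C@@H](OC1=O)[C@H](C(C)C)[C@@H](OC(C)=O)CC(C)=O | intermediate (not isolated)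
26 | CNP0200490.2: 14-membered carbocycle with C1 (S) acetate, C3 (S) hydroxyl and methyl, (E)-C4=C5, C7 (S) methyl, C9 ketone, C15 (R) isopropyl and the C11–C13 (13R) butenolide | CC(=O)O[C@H]1C[C@](C)(O)/C=C/C[C@H](C)CC(=O)CC2=C[C@@H](OC2=O)[C@@H]1C(C)C | target

Total step count: 17. Longest linear sequence: 13 steps (steps 5 to 17); the four-step branch (steps 1 to 4) joins at step 14.

Steps most likely to fail

Step 17. Addition of the alkenylchromium to the hindered, weakly electrophilic methyl ketone across a ring stiffened by the butenolide may be slow, so protodemetalation and oligomerisation can take over, and the facial selectivity at C3 may be poor. The fallback exchanges the order of the two ring closures. It sets out from 23: the same CrCl2/NiCl2 conditions applied to the open-chain iodo triene 23 close the C3–C4 bond first and give the more flexible 15-membered hydroxy macrolactone F1, in which no butenolide constrains the transition state and the E geometry still protects the C9 ketone. Transannular ring-closing metathesis of F1 between the vinyl group and the 2-methylidene unit (second-generation Grubbs catalyst, toluene, 80 °C) then forms the butenolide and comes back to the route at 26.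

Step 10. Enamine addition to the doubly branched aldehyde may be slow, which allows erosion of facial selectivity in a mismatched pairing, epimerisation of C15 through the aldehyde's own enamine and β-elimination of the silyloxy group. The fallback replaces organocatalysis by an auxiliary-controlled acetate aldol. It sets out from 15: doubly deprotonated (S)-2-hydroxy-1,2,2-triphenylethyl acetate (HYTRA; LiN(iPr)2, THF, then MgBr2, addition of 15 at −115 °C) gives the β-hydroxy ester F2 with the (S)-carbinol. Saponification (KOH, MeOH/H2O) gives the β-hydroxy acid F3 and returns the triphenylethanediol. Excess MeLi (Et2O, 0 °C, Me3SiCl quench) converts the carboxylic acid into the methyl ketone and comes back to the route at 17.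

Step 13. The allylic bromide may alkylate DMAP, acylation of the hindered alcohol is slowed by its ring–chain equilibrium with the hemiketal, and the acetate may migrate to the free hydroxyl under the basic conditions. The fallback builds the acid half first, so that no allylic bromide is present at the esterification. It sets out from 6 and uses 19: indium-mediated Barbier allylation of 6 with commercial tert-butyl 2-(bromomethyl)acrylate, C=C(CBr)C(=O)OC(C)(C)C (In powder, THF/H2O), gives the hydroxy tert-butyl ester F4. Dess–Martin oxidation gives the keto ester F5, and CF3CO2H in CH2Cl2 at 0 °C frees the keto acid F6. Yamaguchi esterification of F6 with 19 (2,4,6-trichlorobenzoyl chloride, Et3N, then 19 and DMAP, toluene) comes back to the route at 23.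

Further compounds
F1 | step 17 | (7S,9E,11S,13S,14R,15R)-15-ethenyl-11-hydroxy-7,11-dimethyl-3-methylidene-2,5-dioxo-14-(propan-2-yl)-1-oxacyclopentadec-9-en-13-yl acetate | C=C[C@H]1OC(=O)C(=C)CC(=O)C[C@@H](C)C/C=C/[C@@](C)(O)C[C@H](OC(C)=O)[C@H]1C(C)C
F2 | step 10 | (1S)-2-hydroxy-1,2,2-triphenylethyl (3S,4R,5R)-5-{[tert-butyl(dimethyl)silyl]oxy}-3-hydroxy-4-(propan-2-yl)hept-6-enoate | C=C[C@@H](O[Si](C)(C)C(C)(C)C)[C@H](C(C)C)[C@@H](O)CC(=O)O[C@@H](c1ccccc1)C(O)(c1ccccc1)c1ccccc1
F3 | step 10 | (3S,4R,5R)-5-{[tert-butyl(dimethyl)silyl]oxy}-3-hydroxy-4-(propan-2-yl)hept-6-enoic acid | C=C[C@@H](O[Si](C)(C)C(C)(C)C)[C@H](C(C)C)[C@@H](O)CC(=O)O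
F4 | step 13 | tert-butyl (6S,8E)-4-hydroxy-9-iodo-6-methyl-2-methylidenenon-8-enoate (C4 epimers) | C=C(CC(O)C[C@@H](C)C/C=C/I)C(=O)OC(C)(C)C
F5 | step 13 | tert-butyl (6S,8E)-9-iodo-6-methyl-2-methylidene-4-oxonon-8-enoate | C=C(CC(=O)C[C@@H](C)C/C=C/I)C(=O)OC(C)(C)C
F6 | step 13 | (6S,8E)-9-iodo-6-methyl-2-methylidene-4-oxonon-8-enoic acid | C=C(CC(=O)C[C@@H](C)C/C=C/I)C(=O)O
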